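**Retrosynthetic overview**

1. Target 27 ⇐ hydroxyl-directed epoxidation (ring oxirane, last) ⇐ Luche reduction ⇐ decarboxylative protonation of cyclohexenone 23, which already holds every carbon and both ester groups.
2. 23 ⇐ one-operation [3+3] union of dienal 11 and phosphorane 21: a Michael addition joins the acyloxy-bearing ring carbon to the side-chain-bearing ring carbon, and an intramolecular Wittig reaction joins the future epoxide CH to the methyl-bearing carbon.
3. Enabling feature: in the six-membered carbocycle the carbinol carbon lies between the acyloxy CH and the methyl-bearing epoxide carbon (a masked C–C(=O)–C unit with two different α-carbons), while the other three ring carbons (side-chain CH, CH2, epoxide CH) are the β-, α- and carbonyl carbons of an enal; the ring oxirane is a masked enone alkene.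
4. 11 ⇐ 4-methylpent-3-enoic acid (ynone, asymmetric transfer hydrogenation, angeloylation, Shi epoxidation, ene–yne metathesis, cross-metathesis); 21 ⇐ Meldrum's acid, 2-bromopropanoyl chloride, allyl alcohol and (R)-2-methylbutanoic acid.
5. Ring order: side-chain oxirane (step 5) → cyclohexene (step 12) → ring oxirane (step 15).

Key step: step 12

Remark: the 2-methylbutanoate and the side-chain oxirane carbon are read as (R) and the enoate as the (Z)-angelate; "angeloyl" means (Z)-2-methylbut-2-enoyl, "the side chain" means (3S)-3-(angeloyloxy)-4-[(2R)-3,3-dimethyloxiran-2-yl]but-1-en-2-yl, and centres formed as inconsequential mixtures (16, 17, 19–23) are left undefined in the SMILES.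

**Route**

Step 1
Reactants: 1 4-methylpent-3-enoic acid
Product: 2 N-methoxy-N,4-dimethylpent-3-enamide
Conditions: 1,1'-carbonyldiimidazole (1.1 equiv), CH2Cl2, 0 → 23 °C; then MeNH(OMe)·HCl (1.2 equiv), 23 °C
Reagents that add atoms: N,O-dimethylhydroxylamine hydrochloride, CNOC.Cl
Why: Weinreb amide formation through the acyl imidazole is neutral and should leave the β,γ-alkene in place.

Step 2
Reactants: 2 N-methoxy-N,4-dimethylpent-3-enamide; 3 trimethylsilylacetylene
Product: 4 6-methyl-1-(trimethylsilyl)hept-5-en-1-yn-3-one
Conditions: 3 (1.3 equiv), n-BuLi (1.25 equiv), THF, −78 °C; then 2, −78 → −20 °C; cold aq. NH4Cl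
Reagents that add atoms: none
Why: Weinreb ketone synthesis, in which the chelated tetrahedral intermediate prevents over-addition and the cold quench limits isomerisation of the β,γ-unsaturated ynone.

Step 3
Reactants: 4 6-methyl-1-(trimethylsilyl)hept-5-en-1-yn-3-one
Product: 6 (S)-6-methylhept-5-en-1-yn-3-ol, via silyl carbinol 5 (not isolated)
Conditions: RuCl[(S,S)-TsDPEN](p-cymene) (1 mol %), i-PrOH, 23 °C; then K2CO3 (0.3 equiv), MeOH, 23 °C
Reagents that add atoms: none
Why: Noyori asymmetric transfer hydrogenation of an alkynyl ketone, in which the alkyne acts as the π-substituent so that the (S,S)-catalyst should give the (S)-carbinol, followed by carbonate-mediated methanolysis of the C–Si bond.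

Step 4
Reactants: 6 (S)-6-methylhept-5-en-1-yn-3-ol; 7 angelic acid
Product: 8 (S)-6-methylhept-5-en-1-yn-3-yl angelate
Conditions: 7 (2 equiv), 2,4,6-trichlorobenzoyl chloride (2 equiv), Et3N (2 equiv), toluene, 23 °C; then 6, 80 °C
Reagents that add atoms: none
Why: Yamaguchi-type esterification through the mixed trichlorobenzoic anhydride without DMAP is the established way to make angelates of secondary alcohols without Z-to-E isomerisation to the tiglate.

Step 5
Reactants: 8 (S)-6-methylhept-5-en-1-yn-3-yl angelate
Product: 9 (2S)-1-[(2R)-3,3-dimethyloxiran-2-yl]but-3-yn-2-yl angelate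
Conditions: D-fructose-derived ketone 1,2:4,5-di-O-isopropylidene-β-D-erythro-2,3-hexodiulo-2,6-pyranose (0.3 equiv), Oxone (2KHSO5·KHSO4·K2SO4), K2CO3, Bu4NHSO4 (cat.), MeCN–CH2(OMe)2–aq. Na2B4O7 buffer (pH 10.5), 0 °C
Reagents that add atoms: potassium peroxymonosulfate (the oxidant in Oxone), [K+].[O-]S(=O)(=O)OO
Why: Shi asymmetric epoxidation, in which the chiral dioxirane should attack only the electron-rich trisubstituted alkene (angelate alkene and alkyne are inert) and its spiro transition state should give the (R)-oxirane.

Step 6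
Reactants: 9 (2S)-1-[(2R)-3,3-dimethyloxiran-2-yl]but-3-yn-2-yl angelate
Product: 10 (2S)-1-[(2R)-3,3-dimethyloxiran-2-yl]-3-methylidenepent-4-en-2-yl angelate
Conditions: second-generation Grubbs catalyst RuCl2(=CHPh)(H2IMes)(PCy3) (5 mol %), ethylene (1 atm), CH2Cl2, 23 °C
Reagents that add atoms: ethylene, C=C
Why: Ene–yne cross-metathesis of a terminal propargylic ester with ethylene should give the 2-substituted 1,3-butadiene, the hindered electron-poor angelate alkene staying out of the reaction.

Step 7
Reactants: 10 (2S)-1-[(2R)-3,3-dimethyloxiran-2-yl]-3-methylidenepent-4-en-2-yl angelate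
Product: 11 (2S,4E)-1-[(2R)-3,3-dimethyloxiran-2-yl]-3-methylidene-6-oxohex-4-en-2-yl angelate
Conditions: (E)-crotonaldehyde (5 equiv), second-generation Hoveyda–Grubbs catalyst RuCl2(=CH-2-(i-PrO)C6H4)(H2IMes) (5 mol %), CH2Cl2, 40 °C
Reagents that add atoms: (E)-crotonaldehyde, C/C=C/C=O
Why: Olefin cross-metathesis should occur at the monosubstituted vinyl group of the diene (the 1,1-disubstituted alkene beside the branched carbinol carbon is shielded) and give the E-enal as the thermodynamic isomer.

Step 8
Reactants: 12 Meldrum's acid (2,2-dimethyl-1,3-dioxane-4,6-dione); 13 2-bromopropanoyl chloride; 14 allyl alcohol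
Product: 16 allyl 4-bromo-3-oxopentanoate, via acyl Meldrum's acid 15 (not isolated)
Conditions: pyridine (2 equiv), CH2Cl2, 0 °C; aq. HCl wash; then 14 (1.5 equiv), toluene, 80 °C
Reagents that add atoms: none
Why: C-acylation of Meldrum's acid and thermal alcoholysis through the acyl ketene (loss of acetone and CO2) is the standard β-keto ester synthesis and tolerates the α-bromide.

Step 9
Reactants: 16 allyl 4-bromo-3-oxopentanoate
Product: 17 allyl 4-bromo-2-diazo-3-oxopentanoate
Conditions: 4-acetamidobenzenesulfonyl azide (1.1 equiv), Et3N (1.1 equiv), MeCN, 0 °C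
Reagents that add atoms: 4-acetamidobenzenesulfonyl azide, CC(=O)Nc1ccc(cc1)S(=O)(=O)N=[N+]=[N-]
Why: Regitz diazo transfer to the active methylene of a β-keto ester is fast at 0 °C and should outrun any reaction of the amine at the secondary bromide.

Step 10
Reactants: 17 allyl 4-bromo-2-diazo-3-oxopentanoate; 18 (R)-2-methylbutanoic acid
Product: 19 allyl 4-bromo-2-[(R)-2-methylbutanoyloxy]-3-oxopentanoate
Conditions: Rh2(OAc)4 (1 mol %), 18 (1.5 equiv), CH2Cl2, 23 → 40 °C, slow addition of 17
Reagents that add atoms: none
Why: Rh2(OAc)4-catalysed carbenoid O–H insertion into a carboxylic acid gives the α-acyloxy β-keto ester without touching the acid stereocentre, and the new centre is inconsequential.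

Step 11
Reactants: 19 allyl 4-bromo-2-[(R)-2-methylbutanoyloxy]-3-oxopentanoate
Product: 21 allyl 2-[(R)-2-methylbutanoyloxy]-3-oxo-4-(triphenylphosphoranylidene)pentanoate, via phosphonium bromide 20 (not isolated)
Conditions: PPh3 (1.05 equiv), toluene, 40 °C; then aq. Na2CO3, CH2Cl2, 0 °C; used at once
Reagents that add atoms: triphenylphosphine, c1ccc(cc1)P(c1ccccc1)c1ccccc1
Why: SN2 displacement of the α-keto bromide by the phosphine and deprotonation at the most acidic carbon (between phosphonium and ketone) is the standard preparation of a stabilised acyl ylide, and cold work-up with immediate use should avoid intramolecular Wittig reaction at the acyloxy carbonyl.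

Step 12
Reactants: 11 (2S,4E)-1-[(2R)-3,3-dimethyloxiran-2-yl]-3-methylidene-6-oxohex-4-en-2-yl angelate; 21 allyl 2-[(R)-2-methylbutanoyloxy]-3-oxo-4-(triphenylphosphoranylidene)pentanoate
Product: 23 allyl (6S)-3-methyl-1-[(R)-2-methylbutanoyloxy]-2-oxo-6-(side chain)cyclohex-3-ene-1-carboxylate, via Michael adduct aldehyde 22 (not isolated)
Conditions: 11 (1.0 equiv), 21 (1.3 equiv), (S)-α,α-diphenylprolinol trimethylsilyl ether (20 mol %), LiClO4 (30 mol %), DABCO (30 mol %), CHCl3, 23 °C
Reagents that add atoms: none
Why: Proposed new method: the secondary amine turns dienal 11 into its E-iminium ion, the enolate of the tertiary C–H of 21 (flanked by ester, acyl ylide and acyloxy group) adds to the β-carbon to join the acyloxy-bearing carbon to the side-chain-bearing carbon, and after hydrolysis the aldehyde of 22 is trapped by the internal methyl-substituted acyl ylide in a Wittig olefination that makes the methyl-bearing ring alkene; the closest known reaction type is the amine-catalysed tandem Michael–Wittig (formal carbo-[3+3]) annulation of enals with 4-(triphenylphosphoranylidene)acetoacetates, which has not been shown with a fully substituted α-acyloxy donor or a 4-substituted 2,4-dienal. The one ring is closed by the Wittig step as a 6-exo-trig attack of the ylide carbon on the aldehyde. The side-chain-bearing ring stereocentre is set by the catalyst, whose diphenyl(silyloxy)methyl group shields one face of the s-trans E-iminium ion so that the donor adds to the other face, which by the accepted shielding model is the required (S)-configuration (the enantiomeric amine is equally available); the quaternary acyloxy carbon forms as an epimer mixture that step 13 erases. The step needs 1,4- over 1,6-addition and Michael addition before intermolecular Wittig reaction: the first is favoured by the larger positive charge at the iminium β-carbon and reinforced because the Michael step is reversible while only the 1,4-adduct can leave the equilibrium through the fast six-membered Wittig closure, and the second by the low reactivity of the α-methyl acyl ylide toward an enal at room temperature. The side-chain stereocentres are remote from the reacting carbon, and the angelate and oxirane should be inert to the mild amine conditions.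

Step 13
Reactants: 23 allyl (6S)-3-methyl-1-[(R)-2-methylbutanoyloxy]-2-oxo-6-(side chain)cyclohex-3-ene-1-carboxylate
Product: 25 (1R,6S)-3-methyl-2-oxo-6-(side chain)cyclohex-3-en-1-yl (R)-2-methylbutanoate, via dienol 24 (not isolated)
Conditions: Pd(OAc)2 (5 mol %), PPh3 (15 mol %), HCO2H (4 equiv), Et3N (3 equiv), THF, 0 → 23 °C; crude product taken on at once
Reagents that add atoms: none
Why: Tsuji-type deallylation–decarboxylation–protonation of an allyl β-keto ester, in which zerovalent palladium should ionise the unhindered allyl ester far faster than the hindered secondary allylic angelate and the dienol 24, with its side chain pseudoaxial to avoid A(1,2) strain with the acyloxy group, should be protonated on carbon from the face opposite the side chain to give the cis (kinetic) α-acyloxy ketone.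

Step 14
Reactants: 25 (1R,6S)-3-methyl-2-oxo-6-(side chain)cyclohex-3-en-1-yl (R)-2-methylbutanoate
Product: 26 (1R,2S,6S)-2-hydroxy-3-methyl-6-(side chain)cyclohex-3-en-1-yl (R)-2-methylbutanoate
Conditions: NaBH4 (1.5 equiv), CeCl3·7H2O (1.2 equiv), MeOH, −78 °C; AcOH quench
Reagents that add atoms: none
Why: Luche 1,2-reduction, in which hydride should add axially and anti to the pseudoaxial α-acyloxy group so that the new hydroxyl is cis to both the ester and the side chain, while the low temperature and acidic quench suppress 1,2-acyl migration and removal of the ketone ends the epimerisation risk.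

Step 15
Reactants: 26 (1R,2S,6S)-2-hydroxy-3-methyl-6-(side chain)cyclohex-3-en-1-yl (R)-2-methylbutanoate
Product: 27 (1R,2R,3R,4S,6S)-2-hydroxy-1-methyl-4-(side chain)-7-oxabicyclo[4.1.0]heptan-3-yl (R)-2-methylbutanoate (CNP0181486.1)
Conditions: VO(acac)2 (5 mol %), t-BuOOH (1.5 equiv, in decane), CH2Cl2, 0 → 23 °C
Reagents that add atoms: tert-butyl hydroperoxide, CC(C)(C)OO
Why: Vanadium-catalysed hydroxyl-directed epoxidation should deliver oxygen to the ring alkene syn to the allylic hydroxyl (cis-epoxy alcohol) and far faster than to the 1,1-disubstituted and angelate alkenes, which have no hydroxyl at allylic distance.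

**Compound list**

1 | 4-methylpent-3-enoic acid | CC(C)=CCC(=O)O | starting material
2 | N-methoxy-N,4-dimethylpent-3-enamide | CC(C)=CCC(=O)N(C)OC | intermediate
3 | trimethylsilylacetylene | C#C[Si](C)(C)C | starting material
4 | 6-methyl-1-(trimethylsilyl)hept-5-en-1-yn-3-one | CC(C)=CCC(=O)C#C[Si](C)(C)C | intermediate
5 | (S)-6-methyl-1-(trimethylsilyl)hept-5-en-1-yn-3-ol | C[Si](C)(C)C#C[C@H](CC=C(C)C)O | intermediate (not isolated)
6 | (S)-6-methylhept-5-en-1-yn-3-ol | C#C[C@H](CC=C(C)C)O | intermediate
7 | angelic acid, (Z)-2-methylbut-2-enoic acid | C/C=C(/C)C(=O)O | starting material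
8 | (S)-6-methylhept-5-en-1-yn-3-yl angelate | C#C[C@H](CC=C(C)C)OC(=O)/C(C)=C\C | intermediate
9 | (2S)-1-[(2R)-3,3-dimethyloxiran-2-yl]but-3-yn-2-yl angelate | C#C[C@H](C[C@H]1OC1(C)C)OC(=O)/C(C)=C\C | intermediate
10 | (2S)-1-[(2R)-3,3-dimethyloxiran-2-yl]-3-methylidenepent-4-en-2-yl angelate | C=CC(=C)[C@H](C[C@H]1OC1(C)C)OC(=O)/C(C)=C\C | intermediate
11 | (2S,4E)-1-[(2R)-3,3-dimethyloxiran-2-yl]-3-methylidene-6-oxohex-4-en-2-yl angelate | O=C/C=C/C(=C)[C@H](C[C@H]1OC1(C)C)OC(=O)/C(C)=C\C | intermediate
12 | Meldrum's acid, 2,2-dimethyl-1,3-dioxane-4,6-dione | CC1(C)OC(=O)CC(=O)O1 | starting material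
13 | 2-bromopropanoyl chloride (racemic) | CC(Br)C(Cl)=O | starting material
14 | allyl alcohol | OCC=C | starting material
15 | 5-(2-bromo-1-hydroxypropylidene)-2,2-dimethyl-1,3-dioxane-4,6-dione | CC(Br)C(O)=C1C(=O)OC(C)(C)OC1=O | intermediate (not isolated)
16 | allyl 4-bromo-3-oxopentanoate (racemic) | CC(Br)C(=O)CC(=O)OCC=C | intermediate
17 | allyl 4-bromo-2-diazo-3-oxopentanoate (racemic) | CC(Br)C(=O)C(=[N+]=[N-])C(=O)OCC=C | intermediate
18 | (R)-2-methylbutanoic acid | OC(=O)[C@H](C)CC | starting material
19 | allyl 4-bromo-2-[(R)-2-methylbutanoyloxy]-3-oxopentanoate (diastereomer mixture) | CC(Br)C(=O)C(OC(=O)[C@H](C)CC)C(=O)OCC=C | intermediate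
20 | [5-(allyloxy)-4-[(R)-2-methylbutanoyloxy]-3,5-dioxopentan-2-yl]triphenylphosphonium bromide | CC([P+](c1ccccc1)(c1ccccc1)c1ccccc1)C(=O)C(OC(=O)[C@H](C)CC)C(=O)OCC=C.[Br-] | intermediate (not isolated)
21 | allyl 2-[(R)-2-methylbutanoyloxy]-3-oxo-4-(triphenylphosphoranylidene)pentanoate | CC(=P(c1ccccc1)(c1ccccc1)c1ccccc1)C(=O)C(OC(=O)[C@H](C)CC)C(=O)OCC=C | intermediate
22 | allyl 2-[(R)-2-methylbutanoyloxy]-3-oxo-2-[(1S)-3-oxo-1-(side chain)propyl]-4-(triphenylphosphoranylidene)pentanoate | C=C([C@H](C[C@H]1OC1(C)C)OC(=O)/C(C)=C\C)[C@H](CC=O)C(OC(=O)[C@H](C)CC)(C(=O)OCC=C)C(=O)C(C)=P(c1ccccc1)(c1ccccc1)c1ccccc1 | intermediate (not isolated)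
23 | allyl (6S)-3-methyl-1-[(R)-2-methylbutanoyloxy]-2-oxo-6-(side chain)cyclohex-3-ene-1-carboxylate (epimers at C-1) | C=C([C@H](C[C@H]1OC1(C)C)OC(=O)/C(C)=C\C)[C@@H]1CC=C(C)C(=O)C1(OC(=O)[C@H](C)CC)C(=O)OCC=C | intermediate
24 | (6S)-2-hydroxy-3-methyl-6-(side chain)cyclohexa-1,3-dien-1-yl (R)-2-methylbutanoate | C=C([C@H](C[C@H]1OC1(C)C)OC(=O)/C(C)=C\C)[C@@H]1CC=C(C)C(O)=C1OC(=O)[C@H](C)CC | intermediate (not isolated)
25 | (1R,6S)-3-methyl-2-oxo-6-(side chain)cyclohex-3-en-1-yl (R)-2-methylbutanoate | C=C([C@H](C[C@H]1OC1(C)C)OC(=O)/C(C)=C\C)[C@@H]1CC=C(C)C(=O)[C@@H]1OC(=O)[C@H](C)CC | intermediate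
26 | (1R,2S,6S)-2-hydroxy-3-methyl-6-(side chain)cyclohex-3-en-1-yl (R)-2-methylbutanoate | C=C([C@H](C[C@H]1OC1(C)C)OC(=O)/C(C)=C\C)[C@@H]1CC=C(C)[C@H](O)[C@@H]1OC(=O)[C@H](C)CC | intermediate
27 | (1R,2R,3R,4S,6S)-2-hydroxy-1-methyl-4-(side chain)-7-oxabicyclo[4.1.0]heptan-3-yl (R)-2-methylbutanoate, CNP0181486.1 | C=C([C@H](C[C@H]1OC1(C)C)OC(=O)/C(C)=C\C)[C@@H]1C[C@@H]2O[C@]2(C)[C@H](O)[C@@H]1OC(=O)[C@H](C)CC | target

**Step count and risks**

Total steps: 15. Longest linear sequence: 11 (steps 1–7 and 12–15); steps 8–11 make the second fragment.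

Steps most likely to fail:

Step 12. The fully substituted donor may add too slowly to the hindered iminium β-carbon, the addition may leak into the 1,6-mode, or the ylide may olefinate the dienal intermolecularly before the Michael step. The fallback uses known chemistry, sets out from 16 and 11 and comes back at 23. Bromide 16 is treated with PPh3 and the salt, [5-(allyloxy)-3,5-dioxopentan-2-yl]triphenylphosphonium bromide F1, is deprotonated with aqueous Na2CO3 to allyl 3-oxo-4-(triphenylphosphoranylidene)pentanoate F2. This unhindered methylene donor is of the class for which the amine-catalysed Michael–Wittig annulation is established; under the step-12 conditions with 11 it should give allyl (6R)-3-methyl-2-oxo-6-(side chain)cyclohex-3-ene-1-carboxylate F3 (same spatial arrangement at the side-chain carbon as in 23). Oxidative α-acyloxylation of this β-keto ester with acid 18 (Bu4NI 10 mol %, tert-butyl hydroperoxide, ethyl acetate, in situ hypoiodite catalysis) then forms the C–O bond after the ring and returns to 23.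

Step 13. Ketonisation of the dienol may show poor facial selectivity, the α-acyloxy ketone may epimerise after protonation, the acyl group may migrate within the enediol monoester, or the allylic angelate may ionise at palladium. The fallback sets out from 11 and 16 and comes back at 25; it sets the acyloxy carbon by inversion instead of protonation. Compounds 16 and 11 are taken through F2 to F3 as described above. Pd(PPh3)4 with morpholine removes the allyl ester with decarboxylation to (5R)-2-methyl-5-(side chain)cyclohex-2-en-1-one F4. Its kinetic lithium enolate (LiN(SiMe3)2, THF, −78 °C) is hydroxylated with 2-(phenylsulfonyl)-3-phenyloxaziridine anti to the side chain to give (5S,6S)-6-hydroxy-2-methyl-5-(side chain)cyclohex-2-en-1-one F5. Mitsunobu esterification with acid 18 (PPh3, diisopropyl azodicarboxylate) inverts the carbinol carbon and returns to 25.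

Step 7. The conjugated diene may undergo secondary metathesis or oligomerise, and conversion with the electron-poor partner may stall. The fallback sets out from 9 and comes back at 11. Ene–yne cross-metathesis of alkyne 9 directly with acrolein diethyl acetal (second-generation Hoveyda–Grubbs catalyst, CH2Cl2, 40 °C) should give (2S)-1-[(2R)-3,3-dimethyloxiran-2-yl]-6,6-diethoxy-3-methylidenehex-4-en-2-yl angelate F6 as an E/Z mixture. Mild hydrolysis (oxalic acid on wet silica, or pyridinium p-toluenesulfonate in wet acetone) frees the enal, which should equilibrate to the E-isomer (trace iodine if needed) and return to 11.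

Further compounds
F1 | step 12 | [5-(allyloxy)-3,5-dioxopentan-2-yl]triphenylphosphonium bromide | CC([P+](c1ccccc1)(c1ccccc1)c1ccccc1)C(=O)CC(=O)OCC=C.[Br-]
F2 | step 12 | allyl 3-oxo-4-(triphenylphosphoranylidene)pentanoate | CC(=P(c1ccccc1)(c1ccccc1)c1ccccc1)C(=O)CC(=O)OCC=C
F3 | step 12 | allyl (6R)-3-methyl-2-oxo-6-(side chain)cyclohex-3-ene-1-carboxylate (epimers at C-1) | C=C([C@H](C[C@H]1OC1(C)C)OC(=O)/C(C)=C\C)[C@@H]1CC=C(C)C(=O)C1C(=O)OCC=C
F4 | step 13 | (5R)-2-methyl-5-(side chain)cyclohex-2-en-1-one | C=C([C@H](C[C@H]1OC1(C)C)OC(=O)/C(C)=C\C)[C@@H]1CC=C(C)C(=O)C1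
F5 | step 13 | (5S,6S)-6-hydroxy-2-methyl-5-(side chain)cyclohex-2-en-1-one | C=C([C@H](C[C@H]1OC1(C)C)OC(=O)/C(C)=C\C)[C@@H]1CC=C(C)C(=O)[C@H]1O
F6 | step 7 | (2S)-1-[(2R)-3,3-dimethyloxiran-2-yl]-6,6-diethoxy-3-methylidenehex-4-en-2-yl angelate (E/Z mixture) | CCOC(OCC)C=CC(=C)[C@H](C[C@H]1OC1(C)C)OC(=O)/C(C)=C\C
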